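**Retrosynthetic overview** (butenolide locants: O1, C2 lactone C=O, C3 OMe, C4 aryl, C5 quaternary)
1. Target ← tri-O-benzyl butenolide by hydrogenolysis of three benzyl ethers.
2. Tri-O-benzyl butenolide ← divinyl ester by C4–C5 bond formation: enantioselective reductive Heck cyclisation (5-exo), with C4 as a vinyl triflate and C5 as the α-carbon of the (Z)-enol ester of an arylpyruvate. This one operation closes the butenolide, creates the quaternary centre and turns ArCH= into ArCH2.
3. Enabling feature: C5 carries the ring oxygen O1, the CO2Me group and an arylmethyl group, so it maps onto the O-acylated enol of a methyl arylpyruvate (C5=CH–Ar). C4 is a vinylic carbon β to the lactone carbonyl C2. After insertion the palladium sits on a benzylic carbon flanked only by quaternary C5 and the arene, so no β-hydrogen is available and hydride capture has to follow.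
4. Divinyl ester ← arylpyruvate enol + (triflyloxy)acrylic acid (plain esterification, O1–C2). Enol ← chroman aldehyde (Horner–Wadsworth–Emmons) ← commercial chromene nitrile (Jacobsen–Katsuki epoxidation, benzylic hydrogenolysis). Acid ← 3,4-bis(benzyloxy)benzoic acid + tert-butyl methoxyacetate (crossed Claisen, enol triflation).
5. Ring order: the benzopyran ring is bought and only oxidised; the butenolide is the single ring formed, in step 11.

Key step: step 11

Assumption: the BINAP antipode that leads to (R) at C5 cannot be derived from precedent; (R)-BINAP is written, and (S)-BINAP would be used if insertion occurs on the other alkene face.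
Assumption: the silyloxy phosphonate and tert-butyl 2-methoxyacetate are taken as purchasable reagents.

**Step 1**
Reactants: 1 2,2-dimethyl-2H-chromene-6-carbonitrile
Product: 2 (3R,4R)-3,4-epoxy-2,2-dimethyl-3,4-dihydro-2H-chromene-6-carbonitrile
Conditions: (R,R)-[N,N′-bis(3,5-di-tert-butylsalicylidene)-1,2-cyclohexanediaminato]MnCl (3 mol%), 4-phenylpyridine N-oxide, aq. NaOCl (pH 11.3), CH2Cl2, 0 °C
Reagents that add atoms: sodium hypochlorite, [Na+].[O-]Cl
Why: Jacobsen–Katsuki epoxidation of a cis-disubstituted 2,2-dimethylchromene, the benchmark substrate class; the oxo-manganese species transfers oxygen to one face of the C3=C4 alkene, and the (R,R)-catalyst is expected to give the (3R,4R)-epoxide, which fixes the chroman carbinol centre.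

**Step 2**
Reactants: 2 (3R,4R)-3,4-epoxy-2,2-dimethyl-3,4-dihydro-2H-chromene-6-carbonitrile
Product: 3 (3R)-3-hydroxy-2,2-dimethyl-3,4-dihydro-2H-chromene-6-carbonitrile
Conditions: H2 (1 atm), Pd/C, EtOAc, rt
Reagents that add atoms: none
Why: Palladium-catalysed hydrogenolysis cleaves only the benzylic C4–O bond of the aryl epoxide; the C3–O bond is not benzylic, so the (3R) centre is carried over unchanged.

**Step 3**
Reactants: 3 (3R)-3-hydroxy-2,2-dimethyl-3,4-dihydro-2H-chromene-6-carbonitrile
Product: 4 (3R)-3-(benzyloxy)-2,2-dimethyl-3,4-dihydro-2H-chromene-6-carbonitrile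
Conditions: NaH, BnBr, Bu4NI (cat.), DMF, 0 °C → rt
Reagents that add atoms: benzyl bromide, BrCc1ccccc1
Why: Williamson etherification of the secondary alkoxide; the nitrile has no α-hydrogen and the C3–O bond is not broken.

**Step 4**
Reactants: 4 (3R)-3-(benzyloxy)-2,2-dimethyl-3,4-dihydro-2H-chromene-6-carbonitrile
Product: 6 (3R)-3-(benzyloxy)-2,2-dimethyl-3,4-dihydro-2H-chromene-6-carbaldehyde, via aluminio aldimine 5 (not isolated)
Conditions: iBu2AlH, CH2Cl2, −78 °C; then 1 M HCl, 0 °C
Reagents that add atoms: water, O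
Why: Single hydride addition to the nitrile gives an N-aluminated imine that resists further reduction at low temperature and is hydrolysed to the aldehyde on work-up.

**Step 5**
Reactants: 6 (3R)-3-(benzyloxy)-2,2-dimethyl-3,4-dihydro-2H-chromene-6-carbaldehyde; 7 methyl 2-[(tert-butyldimethylsilyl)oxy]-2-(dimethoxyphosphoryl)acetate
Product: 8 methyl 3-[(3R)-3-(benzyloxy)-2,2-dimethylchroman-6-yl]-2-[(tert-butyldimethylsilyl)oxy]prop-2-enoate (E/Z mixture)
Conditions: LiN(SiMe3)2, THF, −78 °C → rt
Reagents that add atoms: none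
Why: Horner–Wadsworth–Emmons olefination with an α-silyloxy phosphonoacetate gives the silyl enol ether of the arylpyruvate directly; the alkene geometry is irrelevant because it is lost in step 6.

**Step 6**
Reactants: 8 methyl 3-[(3R)-3-(benzyloxy)-2,2-dimethylchroman-6-yl]-2-[(tert-butyldimethylsilyl)oxy]prop-2-enoate
Product: 9 methyl (2Z)-3-[(3R)-3-(benzyloxy)-2,2-dimethylchroman-6-yl]-2-hydroxyprop-2-enoate (enol form of the arylpyruvate ester)
Conditions: Bu4NF, AcOH, THF, 0 °C
Reagents that add atoms: none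
Why: Fluoride-mediated cleavage of the silyl enol ether; the arylpyruvate ester should rest as the hydrogen-bonded, arene-conjugated (Z)-enol, and the acetic acid buffer suppresses its self-aldol reaction.

**Step 7**
Reactants: 10 3,4-bis(benzyloxy)benzoic acid; 11 tert-butyl 2-methoxyacetate
Product: 13 tert-butyl 3-[3,4-bis(benzyloxy)phenyl]-2-methoxy-3-oxopropanoate, via acyl imidazole 12 (not isolated)
Conditions: 10, 1,1′-carbonyldiimidazole, THF, rt; then 11 pre-treated with LiN(SiMe3)2 (2.2 equiv), THF, −78 → 0 °C; 1 M HCl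
Reagents that add atoms: none
Why: Crossed Claisen condensation (C-acylation of an ester enolate by an acyl imidazole); the aroyl partner has no α-hydrogen and the second equivalent of base takes up the acidic β-keto ester, which drives the reaction.

**Step 8**
Reactants: 13 tert-butyl 3-[3,4-bis(benzyloxy)phenyl]-2-methoxy-3-oxopropanoate
Product: 14 tert-butyl (2E)-3-[3,4-bis(benzyloxy)phenyl]-2-methoxy-3-{[(trifluoromethyl)sulfonyl]oxy}prop-2-enoate
Conditions: NaH, Et2O, 0 °C; then Tf2O, −78 → 0 °C
Reagents that add atoms: trifluoromethanesulfonic anhydride, O=S(=O)(OS(=O)(=O)C(F)(F)F)C(F)(F)F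
Why: O-sulfonylation of the sodium-chelated, U-shaped β-keto ester enolate should place OTf cis to the ester carbonyl (E by the sequence rules because of the methoxy group), the geometry the cyclisation needs.

**Step 9**
Reactants: 14 tert-butyl (2E)-3-[3,4-bis(benzyloxy)phenyl]-2-methoxy-3-{[(trifluoromethyl)sulfonyl]oxy}prop-2-enoate
Product: 15 (2E)-3-[3,4-bis(benzyloxy)phenyl]-2-methoxy-3-{[(trifluoromethyl)sulfonyl]oxy}prop-2-enoic acid
Conditions: CF3CO2H/CH2Cl2 (1:4), anisole, 0 °C → rt
Reagents that add atoms: none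
Why: Acidolysis of the tert-butyl ester with loss of isobutene (E1-type); the vinyl triflate, the enol ether and the aryl benzyl ethers should tolerate brief exposure to trifluoroacetic acid.

**Step 10**
Reactants: 15 (2E)-3-[3,4-bis(benzyloxy)phenyl]-2-methoxy-3-{[(trifluoromethyl)sulfonyl]oxy}prop-2-enoic acid; 9 methyl (2Z)-3-[(3R)-3-(benzyloxy)-2,2-dimethylchroman-6-yl]-2-hydroxyprop-2-enoate
Product: 17 methyl (2Z)-3-[(3R)-3-(benzyloxy)-2,2-dimethylchroman-6-yl]-2-({(2E)-3-[3,4-bis(benzyloxy)phenyl]-2-methoxy-3-{[(trifluoromethyl)sulfonyl]oxy}prop-2-enoyl}oxy)prop-2-enoate, via acid chloride 16 (not isolated)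
Conditions: 15, (COCl)2, DMF (cat.), CH2Cl2, 0 °C; evaporate; then 9, iPr2NEt, CH2Cl2, −40 → 0 °C
Reagents that add atoms: none
Why: O-acylation of the arylpyruvate enol by an acid chloride that has no α-hydrogen (no ketene pathway); the (Z)-enol reacts on oxygen to give the (Z)-enol ester, and the hindered amine and low temperature disfavour conjugate displacement of the triflate.

**Step 11**
Reactants: 17 methyl (2Z)-3-[(3R)-3-(benzyloxy)-2,2-dimethylchroman-6-yl]-2-({(2E)-3-[3,4-bis(benzyloxy)phenyl]-2-methoxy-3-{[(trifluoromethyl)sulfonyl]oxy}prop-2-enoyl}oxy)prop-2-enoate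
Product: 18 methyl (2R)-2-{[(3R)-3-(benzyloxy)-2,2-dimethylchroman-6-yl]methyl}-3-[3,4-bis(benzyloxy)phenyl]-4-methoxy-5-oxo-2,5-dihydrofuran-2-carboxylate
Conditions: Pd(OAc)2 (10 mol%), (R)-BINAP (12 mol%), HCO2Na, DMF, 60 °C
Reagents that add atoms: none
Why: Proposed new method: the zerovalent palladium–BINAP complex adds oxidatively into the C4–OTf bond to give a cationic vinylpalladium species, which inserts the tethered enol-ester alkene (C4 bonds to C5, palladium moves to the benzylic carbon); the resulting η3-benzylpalladium has no β-hydrogen and is intercepted by formate, and decarboxylation followed by C–H reductive elimination gives the benzyl CH2 and returns the catalyst. The closest known reaction types are the enantioselective intramolecular reductive Heck cyclisation of aryl halides or triflates onto tethered 1,1-disubstituted alkenes (oxindoles and dihydrobenzofurans with quaternary centres) and the asymmetric Heck cyclisation that builds quaternary centres on trisubstituted alkenes. The butenolide ring closes in the 5-exo-trig mode through the s-cis rotamer of the enol ester, which requires the cis relation of OTf and carbonyl set in step 8. The C5 stereocentre is set by enantioface selection of the C5=CH alkene during migratory insertion, controlled by the axially chiral bisphosphine on cationic divalent palladium. The step needs 5-exo over 6-endo insertion and insertion ahead of formate reduction of the vinylpalladium: the five-membered transition state, the oxygen substituent on C5 (the cationic pathway delivers carbon to the oxygen-bearing alkene carbon) and the η3-benzyl stabilisation favour 5-exo, and sparingly soluble HCO2Na keeps the hydride concentration low.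

**Step 12**
Reactants: 18 methyl (2R)-2-{[(3R)-3-(benzyloxy)-2,2-dimethylchroman-6-yl]methyl}-3-[3,4-bis(benzyloxy)phenyl]-4-methoxy-5-oxo-2,5-dihydrofuran-2-carboxylate
Product: 19 methyl (2R)-3-(3,4-dihydroxyphenyl)-2-{[(3R)-3-hydroxy-2,2-dimethyl-3,4-dihydro-2H-chromen-6-yl]methyl}-4-methoxy-5-oxo-2,5-dihydrofuran-2-carboxylate
Conditions: H2 (1 atm), Pd/C, EtOAc/MeOH, rt
Reagents that add atoms: none
Why: Hydrogenolysis of the three benzyl ethers; the tetrasubstituted, ester-conjugated enol-ether alkene and the non-benzylic C–O bonds at both stereocentres should remain untouched, so neither centre is affected.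

**Compound list**
1 | 2,2-dimethyl-2H-chromene-6-carbonitrile | N#Cc1ccc2c(c1)C=CC(C)(C)O2 | starting material
2 | (3R,4R)-3,4-epoxy-2,2-dimethyl-3,4-dihydro-2H-chromene-6-carbonitrile | N#Cc1ccc2c(c1)[C@H]1O[C@H]1C(C)(C)O2 | intermediate
3 | (3R)-3-hydroxy-2,2-dimethyl-3,4-dihydro-2H-chromene-6-carbonitrile | N#Cc1ccc2c(c1)C[C@@H](O)C(C)(C)O2 | intermediate
4 | (3R)-3-(benzyloxy)-2,2-dimethyl-3,4-dihydro-2H-chromene-6-carbonitrile | N#Cc1ccc2c(c1)C[C@@H](OCc1ccccc1)C(C)(C)O2 | intermediate
5 | N-(diisobutylaluminio)aldimine of aldehyde 6 (not isolated) | CC(C)C[Al](CC(C)C)N=Cc1ccc2c(c1)C[C@@H](OCc1ccccc1)C(C)(C)O2 | intermediate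
6 | (3R)-3-(benzyloxy)-2,2-dimethyl-3,4-dihydro-2H-chromene-6-carbaldehyde | O=Cc1ccc2c(c1)C[C@@H](OCc1ccccc1)C(C)(C)O2 | intermediate
7 | methyl 2-[(tert-butyldimethylsilyl)oxy]-2-(dimethoxyphosphoryl)acetate | COC(=O)C(O[Si](C)(C)C(C)(C)C)P(=O)(OC)OC | starting material
8 | methyl 3-[(3R)-3-(benzyloxy)-2,2-dimethylchroman-6-yl]-2-[(tert-butyldimethylsilyl)oxy]prop-2-enoate (E/Z mixture) | COC(=O)C(O[Si](C)(C)C(C)(C)C)=Cc1ccc2c(c1)C[C@@H](OCc1ccccc1)C(C)(C)O2 | intermediate
9 | methyl (2Z)-3-[(3R)-3-(benzyloxy)-2,2-dimethylchroman-6-yl]-2-hydroxyprop-2-enoate (enol of the arylpyruvate ester) | COC(=O)/C(O)=C/c1ccc2c(c1)C[C@@H](OCc1ccccc1)C(C)(C)O2 | intermediate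
10 | 3,4-bis(benzyloxy)benzoic acid | OC(=O)c1ccc(OCc2ccccc2)c(OCc2ccccc2)c1 | starting material
11 | tert-butyl 2-methoxyacetate | COCC(=O)OC(C)(C)C | starting material
12 | [3,4-bis(benzyloxy)phenyl](1H-imidazol-1-yl)methanone (not isolated) | O=C(c1ccc(OCc2ccccc2)c(OCc2ccccc2)c1)n1ccnc1 | intermediate
13 | tert-butyl 3-[3,4-bis(benzyloxy)phenyl]-2-methoxy-3-oxopropanoate (racemic, enolisable) | COC(C(=O)OC(C)(C)C)C(=O)c1ccc(OCc2ccccc2)c(OCc2ccccc2)c1 | intermediate
14 | tert-butyl (2E)-3-[3,4-bis(benzyloxy)phenyl]-2-methoxy-3-{[(trifluoromethyl)sulfonyl]oxy}prop-2-enoate | CO/C(C(=O)OC(C)(C)C)=C(/OS(=O)(=O)C(F)(F)F)c1ccc(OCc2ccccc2)c(OCc2ccccc2)c1 | intermediate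
15 | (2E)-3-[3,4-bis(benzyloxy)phenyl]-2-methoxy-3-{[(trifluoromethyl)sulfonyl]oxy}prop-2-enoic acid | CO/C(C(=O)O)=C(/OS(=O)(=O)C(F)(F)F)c1ccc(OCc2ccccc2)c(OCc2ccccc2)c1 | intermediate
16 | (2E)-3-[3,4-bis(benzyloxy)phenyl]-2-methoxy-3-{[(trifluoromethyl)sulfonyl]oxy}prop-2-enoyl chloride (not isolated) | CO/C(C(=O)Cl)=C(/OS(=O)(=O)C(F)(F)F)c1ccc(OCc2ccccc2)c(OCc2ccccc2)c1 | intermediate
17 | methyl (2Z)-3-[(3R)-3-(benzyloxy)-2,2-dimethylchroman-6-yl]-2-({(2E)-3-[3,4-bis(benzyloxy)phenyl]-2-methoxy-3-{[(trifluoromethyl)sulfonyl]oxy}prop-2-enoyl}oxy)prop-2-enoate | COC(=O)/C(OC(=O)/C(OC)=C(\OS(=O)(=O)C(F)(F)F)c1ccc(OCc2ccccc2)c(OCc2ccccc2)c1)=C/c1ccc2c(c1)C[C@@H](OCc1ccccc1)C(C)(C)O2 | intermediate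
18 | methyl (2R)-2-{[(3R)-3-(benzyloxy)-2,2-dimethylchroman-6-yl]methyl}-3-[3,4-bis(benzyloxy)phenyl]-4-methoxy-5-oxo-2,5-dihydrofuran-2-carboxylate | COC(=O)[C@]1(Cc2ccc3c(c2)C[C@@H](OCc2ccccc2)C(C)(C)O3)OC(=O)C(OC)=C1c1ccc(OCc2ccccc2)c(OCc2ccccc2)c1 | intermediate
19 | methyl (2R)-3-(3,4-dihydroxyphenyl)-2-{[(3R)-3-hydroxy-2,2-dimethyl-3,4-dihydro-2H-chromen-6-yl]methyl}-4-methoxy-5-oxo-2,5-dihydrofuran-2-carboxylate | COC(=O)[C@]1(Cc2ccc3c(c2)C[C@@H](O)C(C)(C)O3)OC(=O)C(OC)=C1c1ccc(O)c(O)c1 | target

**Totals**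
Total step count: 12. Longest linear sequence: 9 steps (steps 1–6, 10, 11, 12).

**Steps most likely to fail**

Step 11 (Proposed new method). Formate reduction of the vinylpalladium may outrun insertion (hydrodetriflation). Insertion may go 6-endo and, after β-hydride loss, aromatise to a 2-pyranone. Formate may cleave the activated enol ester. Facial selectivity may be low or opposite.
Fallback (known chemistry, sets out from 9, returns at 18): the ring is built by a catalytic asymmetric aldol addition to the α-keto ester followed by lactonisation instead of by carbopalladation. Commercial 3,4-bis(benzyloxy)benzaldehyde and phosphonate 7, under the conditions of step 5, give methyl 3-[3,4-bis(benzyloxy)phenyl]-2-[(tert-butyldimethylsilyl)oxy]prop-2-enoate F1. Compound 9 reacts through its keto tautomer, which chelates divalent copper through both carbonyl oxygens. With F1 and Cu(OTf)2/(R,R)-tBu-box (10 mol%) in CH2Cl2 at −40 °C (Mukaiyama aldol addition to a pyruvate-type ester) it should give dimethyl (2R)-2-{[(3R)-3-(benzyloxy)-2,2-dimethylchroman-6-yl]methyl}-3-[3,4-bis(benzyloxy)phenyl]-2-[(tert-butyldimethylsilyl)oxy]-4-oxopentanedioate F2. The (R) carbinol is expected because the (S,S)-ligand is known to direct enolsilanes to the opposite face of pyruvates. HF·pyridine in MeCN removes the silyl group, and the tertiary alcohol lactonises onto the keto ester to give methyl (2R)-2-{[(3R)-3-(benzyloxy)-2,2-dimethylchroman-6-yl]methyl}-3-[3,4-bis(benzyloxy)phenyl]-4-hydroxy-5-oxo-2,5-dihydrofuran-2-carboxylate F3. Me3SiCHN2 in toluene/MeOH methylates the acidic enol hydroxyl and gives 18.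

Step 10. The triflate may be lost by conjugate addition–elimination of the enolate or the amine at C4, acylation may occur on carbon instead of oxygen, and the enol ester geometry may scramble.
Fallback (sets out from 9 and 10, returns at 17): the order of bond formation is changed so that no triflyloxy acid chloride is needed. Compound 9 is acylated with commercial methoxyacetyl chloride (pyridine, CH2Cl2, 0 °C) to methyl (2Z)-3-[(3R)-3-(benzyloxy)-2,2-dimethylchroman-6-yl]-2-[(methoxyacetyl)oxy]prop-2-enoate F4. Acid 10 is converted with (COCl)2/DMF (cat.) into 3,4-bis(benzyloxy)benzoyl chloride F5. A titanium-mediated crossed Claisen condensation of F4 with F5 (TiCl4, Bu3N, N-methylimidazole, CH2Cl2, −45 °C) gives methyl (2Z)-3-[(3R)-3-(benzyloxy)-2,2-dimethylchroman-6-yl]-2-({3-[3,4-bis(benzyloxy)phenyl]-2-methoxy-3-oxopropanoyl}oxy)prop-2-enoate F6. Chelation-controlled triflation as in step 8 (NaH, Tf2O) then leads to 17.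

Step 12. Cleavage of the hindered secondary benzyl ether may be slow, and on long exposure the enol-ether double bond may be saturated or the allylic lactone C5–O1 bond hydrogenolysed.
Fallback (sets out from 18, returns at 19): Lewis-acid debenzylation instead of hydrogenolysis, with BCl3 and pentamethylbenzene as cation scavenger in CH2Cl2 at −78 °C, converts 18 directly into 19; no new compound is made (F0).

**Further compounds**
F1 | step 11 | methyl 3-[3,4-bis(benzyloxy)phenyl]-2-[(tert-butyldimethylsilyl)oxy]prop-2-enoate | COC(=O)C(O[Si](C)(C)C(C)(C)C)=Cc1ccc(OCc2ccccc2)c(OCc2ccccc2)c1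
F2 | step 11 | dimethyl (2R)-2-{[(3R)-3-(benzyloxy)-2,2-dimethylchroman-6-yl]methyl}-3-[3,4-bis(benzyloxy)phenyl]-2-[(tert-butyldimethylsilyl)oxy]-4-oxopentanedioate (C3 epimers) | COC(=O)C(=O)C(c1ccc(OCc2ccccc2)c(OCc2ccccc2)c1)[C@@](Cc1ccc2c(c1)C[C@@H](OCc1ccccc1)C(C)(C)O2)(O[Si](C)(C)C(C)(C)C)C(=O)OC
F3 | step 11 | methyl (2R)-2-{[(3R)-3-(benzyloxy)-2,2-dimethylchroman-6-yl]methyl}-3-[3,4-bis(benzyloxy)phenyl]-4-hydroxy-5-oxo-2,5-dihydrofuran-2-carboxylate | COC(=O)[C@]1(Cc2ccc3c(c2)C[C@@H](OCc2ccccc2)C(C)(C)O3)OC(=O)C(O)=C1c1ccc(OCc2ccccc2)c(OCc2ccccc2)c1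
F4 | step 10 | methyl (2Z)-3-[(3R)-3-(benzyloxy)-2,2-dimethylchroman-6-yl]-2-[(methoxyacetyl)oxy]prop-2-enoate | COC(=O)/C(OC(=O)COC)=C/c1ccc2c(c1)C[C@@H](OCc1ccccc1)C(C)(C)O2
F5 | step 10 | 3,4-bis(benzyloxy)benzoyl chloride | O=C(Cl)c1ccc(OCc2ccccc2)c(OCc2ccccc2)c1
F6 | step 10 | methyl (2Z)-3-[(3R)-3-(benzyloxy)-2,2-dimethylchroman-6-yl]-2-({3-[3,4-bis(benzyloxy)phenyl]-2-methoxy-3-oxopropanoyl}oxy)prop-2-enoate | COC(=O)/C(OC(=O)C(OC)C(=O)c1ccc(OCc2ccccc2)c(OCc2ccccc2)c1)=C/c1ccc2c(c1)C[C@@H](OCc1ccccc1)C(C)(C)O2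
F0 | step 12 | none | none
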